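I began from a balance for a closed flask: cE + cQ + cJ + cX stays at the E charged, X being my name for whatever the readings did not show.

| flask | E | D | remark | time |
|---|---|---|---|---|
| north | 0.50 M | 0.52 M | run made earlier |  |
| south | 0.50 M | 0.65 M | run made earlier |  |
| north-east | 0.50 M | 0.58 M | run made earlier |  |
| Thursday's | 0.50 M | 0.500 M |  | 80 min |
| Monday's | 0.50 M | 0.750 M |  | 80 min |

| run | time / min | J / % | E / % | Q / % |
|---|---|---|---|---|
| north | 4.00 | 20.9 | 16.6 | 17.1 |
| north | 10.0 | 41.3 | 1.8 | 4.7 |
| north | 20.0 | 45.8 | 0.1 | 0.9 |
| north | 30.0 | 46.1 | 0.2 | 0 |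
| north | 40.0 | 46.8 | 0 | 0.3 |
| south | 8.00 | 32.6 | 1.5 | 6.1 |
| south | 15.0 | 38.9 | 0.1 | 0 |
| south | 25.0 | 40.1 | 0.2 | 0 |
| south | 30.0 | 39.9 | 0.1 | 0.1 |
| south | 40.0 | 39.3 | 0 | 0 |
| north-east | 3.00 | 13.6 | 22.8 | 17.4 |
| north-east | 6.00 | 28.5 | 6.3 | 11.5 |
| north-east | 12.0 | 40.6 | 0.6 | 2.6 |
| north-east | 20.0 | 43.0 | 0.3 | 0.4 |
| north-east | 40.0 | 43.0 | 0 | 0 |

(readings scatter by 0.3 percentage points)

- the numbers in the tables scatter by 0.3 percentage points (one standard deviation)

- which of these there is most of at the end, counted by the E in it, Thursday's (J / Q / E)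
- which of these there is most of at the end, counted by the E in it, Monday's (J / Q / E)
- final amount of the leader among these, as a percentage of the E charged, in Thursday's
- final amount of the leader among these, as a percentage of the E charged, in Monday's

With the main road alone, E through Q to J, the balance puts J at 100% at the end. But the last readings of J average 46.5% in the north run and 39.8% in the south run, so X held the rest, and the south run, with its higher D, lost more.

So I added one step: X forms beside J, with cX/cJ = s·cD and D held at its charge. That s drifted, from 2.22 L mol⁻¹ in the north run to 2.33 L mol⁻¹ in the south run.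

Then I let each X cost one D, which was my assumption. Integrated, cD(end) = cD(start)·exp(−s·cJ). The north, south and north-east runs, the last on a mean J of 43.0%, now read 3.11 L mol⁻¹, 3.13 L mol⁻¹ and 3.14 L mol⁻¹. Their mean is 3.13 L mol⁻¹. This s, the selectivity factor, is X formed per J formed and per unit of cD.

In the north run E and Q read 0% and 0.3% at 40.0 min, so I reckoned 80 min as the end. For Thursday's flask, D held at its charge gives cJ = 0.195 M. Using D up raises that: cJ plus the D spent must equal the E charged. Newton's correction gives 0.236 M, then 0.238 M, which is 47.5%. For Monday's flask the same path runs 0.149 M, 0.178 M, 0.179 M, which is 35.7%.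

The forecast named J as leader in both flasks, with 47.5% on Thursday's and 35.7% on Monday's, noting that “more D means less J”.

The flasks gave J as leader in both, with 47.4% on Thursday's and 35.7% on Monday's.

    E + D → X (k = 0.0110 L mol⁻¹ s⁻¹)
    Q → J (k = 0.00560 s⁻¹)
    E → Q (k = 0.00350 s⁻¹)

With Monday's J, s leaves 57.2% of the D charged, and Monday's flask holds 57.1% at 80.0 min. In the equations s answers to the constant of E + D over that of E → Q. The neighbouring flask is Monday's with 2.0 M of E, so 0.375 equiv of D to E. As a first step I let the D go, which puts cJ at 1.25 M, and s then leaves 2.00% of that D, so by my reckoning nearly all of it is used. The balance makes J 63.2% of the E charged. The neighbouring flask gave 63.2%, with 1.9% of its D left.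

The runs were generated by integration with made-up constants.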